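**Plan**

- Retrosynthesis: cut C4'–Br (HBr across a C4'=C5' alkene, which also removes a silyl mask), then C3'–Cl (inversion of an allylic alcohol), then the oxane O–C6/C5–Br pair (bromoetherification), then C3'–C4' and C5'–C6' of the carbocycle (two-carbon ring expansion of a cyclobutanone by an alkyne), then the cyclobutanone (ketene [2+2] on the vinyl group of linalool).
- Forward: (R)-linalool → temporary bromo-ether ring → cyclobutanone (future C3', C2', C1', C6') → unmasking → nickel-catalysed insertion of silylpropyne (adds C4', C5') to give the cyclohexenone → oxane ring → Cl → Br.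
- Enabling feature: C1' lies between two CH2 groups (C2', C6') and 1,3 to C3', so removing C4'–C5' leaves a 3-substituted cyclobutanone with prochiral C1'. Its carbonyl becomes C3' (future C–Cl) and the alkyne methyl carbon becomes C4' (future C–Br). The resulting enone therefore encodes "Br tertiary / Cl secondary", the reverse of what Br+/Cl– addition to the ring alkene would be expected to give.
- Stereochemistry: oxane C2 comes from (R)-linalool; C1' from ligand-controlled choice between the two C(O)–CH2 bonds in the key step; oxane C5 from chair-like anti bromoetherification; C3' from axial hydride delivery followed by SN2 inversion; C4' from anti, diaxial bromide capture.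

Key step: step 4

Assumption: (R)-(−)-linalool of high enantiomeric purity is taken as commercial. Compounds 2, 5 and 6 are carried as stereoisomer mixtures at centres that disappear in step 3, so those centres are left undefined in their SMILES.

Step 1
Reactants: 1 (R)-(−)-linalool
Product: 2 (6R)-3-bromo-6-ethenyl-2,2,6-trimethyloxane (both C3 epimers)
Conditions: NBS, CH2Cl2, 0 °C
Reagents that add atoms: N-bromosuccinimide, O=C1CCC(=O)N1Br
Why: Bromoetherification (6-endo, Markovnikov opening of the bromonium ion at the tertiary carbon) locks the nucleophilic trisubstituted alkene and the alcohol into a temporary oxane ring, so that the vinyl group is the only alkene left for step 2; the bromide configuration is irrelevant because the ring is opened again in step 3.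

Step 2
Reactants: 2 (6R)-3-bromo-6-ethenyl-2,2,6-trimethyloxane; 3 trichloroacetyl chloride
Product: 5 2,2-dichloro-3-[(2R)-5-bromo-2,6,6-trimethyloxan-2-yl]cyclobutan-1-one, via dichloroketene 4 (not isolated)
Conditions: Zn–Cu couple, POCl3, Et2O, 25–35 °C
Reagents that add atoms: none
Why: Ketene–alkene [2+2] cycloaddition, in which dichloroketene made in situ by zinc dechlorination of 3 should add to the monosubstituted vinyl group with its carbonyl carbon on the terminal CH2 (3-substituted cyclobutanone regiochemistry), while the di-tertiary ether oxygen is too hindered for O-acylation and Claisen-type side reactions.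

Step 3
Reactants: 5 2,2-dichloro-3-[(2R)-5-bromo-2,6,6-trimethyloxan-2-yl]cyclobutan-1-one
Product: 7 3-[(2R)-2-hydroxy-6-methylhept-5-en-2-yl]cyclobutan-1-one, via dechlorinated bromoether cyclobutanone 6 (not isolated)
Conditions: Zn dust, AcOH, 25 → 70 °C
Reagents that add atoms: none
Why: Zinc should first reduce the two activated α-C–Cl bonds (reductive dehalogenation of an α,α-dichloroketone) and then, on warming, effect Boord-type reductive elimination of the β-bromo ether, which removes the temporary ring and returns the tertiary alcohol and the trisubstituted alkene, so that all isomers of 5 converge on one ketone whose ring carbon C3 is prochiral.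

Step 4
Reactants: 7 3-[(2R)-2-hydroxy-6-methylhept-5-en-2-yl]cyclobutan-1-one; 8 1-(trimethylsilyl)propyne
Product: 9 (5S)-5-[(2R)-2-hydroxy-6-methylhept-5-en-2-yl]-2-methyl-3-(trimethylsilyl)cyclohex-2-en-1-one
Conditions: 8 (3 equiv), Ni(cod)2 (10 mol %), BINOL-derived N,N-bis(1-phenylethyl)phosphoramidite (20 mol %; all-like diastereomer, the enantiomer that furnishes the 5S enone being chosen by trial), toluene, 90 °C, sealed tube
Reagents that add atoms: none
Why: Proposed new method: zerovalent nickel should couple the ketone C=O and the alkyne oxidatively to a spiro oxanickelacyclopentene (silyl-bearing carbon on nickel, methyl-bearing carbon on the former carbonyl carbon), strain-driven β-carbon elimination should then cleave one cyclobutane C(O)–CH2 bond to a seven-membered nickelacycle, and C(sp3)–C(sp2) reductive elimination should release the cyclohexenone, a net insertion of the two alkyne carbons into the four-membered ring. The closest known reaction type is the nickel/trialkylphosphine-catalysed intermolecular alkyne insertion into 3-substituted cyclobutanones, and the closest stereochemical precedent is the nickel/phosphoramidite-catalysed enantioselective intramolecular alkene insertion into prochiral cyclobutanones; new here is ligand-controlled selection between the two diastereotopic C(O)–CH2 bonds in the intermolecular alkyne case. The six-membered ring is closed by reductive elimination from the seven-membered metallacycle (a formal [4+2] union of the C(O)–C–C–C unit of 7 with the two alkyne carbons), not by a polar cyclization. The one new stereocentre, C5 of the enone (C1' of the target), comes from the prochiral C3 of 7 and should be fixed in the β-carbon elimination by the chiral ligand, because the substrate itself exerts little bias (the neighbouring carbinol carbon differs only in methyl versus alkyl chain). Regioselectivity (methyl next to the carbonyl) is secured by the silyl group, which prefers the nickel-bound position as in nickel-mediated carbonyl–silylalkyne couplings, and chemoselectivity is secured because the trisubstituted alkene and the tertiary alcohol neither insert nor bind competitively and 7 carries no carbon–halogen bond that could add oxidatively to nickel.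

Step 5
Reactants: 9 (5S)-5-[(2R)-2-hydroxy-6-methylhept-5-en-2-yl]-2-methyl-3-(trimethylsilyl)cyclohex-2-en-1-one
Product: 10 (5S)-5-[(2R,5S)-5-bromo-2,6,6-trimethyloxan-2-yl]-2-methyl-3-(trimethylsilyl)cyclohex-2-en-1-one
Conditions: TBCO, MeNO2, 0 °C
Reagents that add atoms: 2,4,4,6-tetrabromocyclohexa-2,5-dien-1-one (TBCO), O=C1C(Br)=CC(Br)(Br)C=C1Br
Why: Bromoetherification through a chair-like 6-endo transition state with anti addition should place Br equatorial and the larger cyclohexenyl group of the carbinol carbon equatorial (methyl axial), which sets the (5S) bromide trans to the carbocycle, while the electron-poor silyl enone alkene is not attacked and the minor bromide epimer or any five-membered ether is removed by chromatography.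

Step 6
Reactants: 10 (5S)-5-[(2R,5S)-5-bromo-2,6,6-trimethyloxan-2-yl]-2-methyl-3-(trimethylsilyl)cyclohex-2-en-1-one
Product: 11 (1R,5S)-5-[(2R,5S)-5-bromo-2,6,6-trimethyloxan-2-yl]-2-methyl-3-(trimethylsilyl)cyclohex-2-en-1-ol
Conditions: NaBH4, CeCl3·7H2O, MeOH, −78 °C
Reagents that add atoms: none
Why: Luche 1,2-reduction, in which hydride should add axially to the half-chair enone that carries the oxanyl group pseudo-equatorially (as in the reduction of carvone to cis-carveol), giving the equatorial alcohol cis to that group, with the hindered secondary bromide inert.

Step 7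
Reactants: 11 (1R,5S)-5-[(2R,5S)-5-bromo-2,6,6-trimethyloxan-2-yl]-2-methyl-3-(trimethylsilyl)cyclohex-2-en-1-ol
Product: 12 (2R,5S)-5-bromo-2-[(1R,5S)-5-chloro-4-methyl-3-(trimethylsilyl)cyclohex-3-en-1-yl]-2,6,6-trimethyloxane
Conditions: PPh3, hexachloroacetone, CH2Cl2, −20 → 0 °C
Reagents that add atoms: hexachloroacetone, ClC(Cl)(Cl)C(=O)C(Cl)(Cl)Cl
Why: Appel-type chlorination, in which SN2 displacement of the alkoxyphosphonium group by chloride should invert the allylic carbinol carbon so that Cl becomes pseudo-axial and trans to the oxanyl group, the silyl group on the distal alkene carbon blocking the SN2' pathway.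

Step 8
Reactants: 12 (2R,5S)-5-bromo-2-[(1R,5S)-5-chloro-4-methyl-3-(trimethylsilyl)cyclohex-3-en-1-yl]-2,6,6-trimethyloxane
Product: 14 deoxy isocaespitol [(2R,5S)-5-bromo-2-[(1R,3S,4S)-4-bromo-3-chloro-4-methylcyclohexyl]-2,6,6-trimethyloxane], via desilylated allylic chloride 13 (not isolated)
Conditions: HBr (2.5 equiv), CH2Cl2, −78 → −40 °C; NaHCO3 quench
Reagents that add atoms: hydrogen bromide, Br
Why: ipso-Protodesilylation of the vinylsilane (through the tertiary β-silyl cation) followed by Markovnikov ionic hydrobromination of the resulting trisubstituted alkene, in which the tertiary cation at C4' is bridged by the neighbouring axial chlorine and bromide should enter anti and axially, giving the trans-diaxial tertiary bromide with the methyl equatorial and placing Br on the tertiary and Cl on the secondary carbon by construction.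

**Compound list**

1 | (R)-(−)-linalool, (3R)-3,7-dimethylocta-1,6-dien-3-ol | C=C[C@](C)(O)CCC=C(C)C | starting material
2 | (6R)-3-bromo-6-ethenyl-2,2,6-trimethyloxane (temporary bromo-ether, C3 epimers) | C=C[C@@]1(C)CCC(Br)C(C)(C)O1 | intermediate
3 | trichloroacetyl chloride | ClC(=O)C(Cl)(Cl)Cl | starting material
4 | dichloroketene (not isolated) | ClC(Cl)=C=O | intermediate
5 | 2,2-dichloro-3-[(2R)-5-bromo-2,6,6-trimethyloxan-2-yl]cyclobutan-1-one (isomer mixture) | O=C1CC([C@@]2(C)CCC(Br)C(C)(C)O2)C1(Cl)Cl | intermediate
6 | 3-[(2R)-5-bromo-2,6,6-trimethyloxan-2-yl]cyclobutan-1-one (not isolated) | O=C1CC(C1)[C@@]2(C)CCC(Br)C(C)(C)O2 | intermediate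
7 | 3-[(2R)-2-hydroxy-6-methylhept-5-en-2-yl]cyclobutan-1-one | O=C1CC(C1)[C@](C)(O)CCC=C(C)C | intermediate
8 | 1-(trimethylsilyl)propyne | CC#C[Si](C)(C)C | starting material
9 | (5S)-5-[(2R)-2-hydroxy-6-methylhept-5-en-2-yl]-2-methyl-3-(trimethylsilyl)cyclohex-2-en-1-one | CC(C)=CCC[C@@](C)(O)[C@@H]1CC([Si](C)(C)C)=C(C)C(=O)C1 | intermediate
10 | (5S)-5-[(2R,5S)-5-bromo-2,6,6-trimethyloxan-2-yl]-2-methyl-3-(trimethylsilyl)cyclohex-2-en-1-one | CC1(C)O[C@@](C)([C@@H]2CC([Si](C)(C)C)=C(C)C(=O)C2)CC[C@@H]1Br | intermediate
11 | (1R,5S)-5-[(2R,5S)-5-bromo-2,6,6-trimethyloxan-2-yl]-2-methyl-3-(trimethylsilyl)cyclohex-2-en-1-ol | CC1(C)O[C@@](C)([C@@H]2CC([Si](C)(C)C)=C(C)[C@H](O)C2)CC[C@@H]1Br | intermediate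
12 | (2R,5S)-5-bromo-2-[(1R,5S)-5-chloro-4-methyl-3-(trimethylsilyl)cyclohex-3-en-1-yl]-2,6,6-trimethyloxane | CC1(C)O[C@@](C)([C@@H]2CC([Si](C)(C)C)=C(C)[C@@H](Cl)C2)CC[C@@H]1Br | intermediate
13 | (2R,5S)-5-bromo-2-[(1R,5S)-5-chloro-4-methylcyclohex-3-en-1-yl]-2,6,6-trimethyloxane (not isolated) | CC1(C)O[C@@](C)([C@@H]2CC=C(C)[C@@H](Cl)C2)CC[C@@H]1Br | intermediate
14 | deoxy isocaespitol, (2R,5S)-5-bromo-2-[(1R,3S,4S)-4-bromo-3-chloro-4-methylcyclohexyl]-2,6,6-trimethyloxane | CC1(C)O[C@@](C)([C@@H]2CC[C@](C)(Br)[C@@H](Cl)C2)CC[C@@H]1Br | target

**Totals**

Total step count: 8. Longest linear sequence: 8 steps (1 → 14).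

**Steps most likely to fail**

Step 4. The chiral ligand may fail to discriminate the two diastereotopic C(O)–CH2 bonds in the β-carbon elimination, so that control at C5 is lost, or it may slow insertion enough for alkyne oligomerization to take over. The fallback gives up asymmetric induction and uses known chemistry. It sets out from 7: the established achiral protocol for alkyne insertion into 3-substituted cyclobutanones (Ni(cod)2, PCy3, toluene, 100 °C) with 8 should give 9 together with its C5 epimer, (5R)-5-[(2R)-2-hydroxy-6-methylhept-5-en-2-yl]-2-methyl-3-(trimethylsilyl)cyclohex-2-en-1-one F1. Because the carbinol centre is already fixed, the two are diastereomers and not enantiomers, so the control element changes from the catalyst to a physical separation (chromatography, at the latest after step 5, where the oxane makes the epimers more rigid). The route is rejoined at 9, with at most half of the material.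

Step 5. Facial selectivity in the chair-like bromonium opening may be poor, since an axial methyl and an axial ring substituent are not far apart in energy, and some 5-exo closure may leak through. The fallback replaces kinetic bromonium capture by a reversible, thermodynamically controlled mercury-mediated cyclization. It sets out from 9: Hg(OCOCF3)2 in MeNO2 at 0 °C followed by aqueous KBr should give the equatorial organomercuric bromide, the HgBr analogue of 10 with the same configuration F2. Brominative demercuration with retention (Br2, LiBr, pyridine, 0 °C) then returns to the route at 10.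

Step 8. The excess of strong acid may ionize the oxane C–O bonds (reversal of the bromoetherification, ether cleavage) or the allylic C–Cl bond before the second protonation, and halogen scrambling may follow. The fallback separates the two events and forms the C–Br bond by a neutral radical process. It sets out from 12: protodesilylation with a weaker acid (TFA, CH2Cl2, −20 °C) and isolation of 13, then cobalt-hydride hydrogen-atom-transfer Markovnikov hydrobromination (Co(acac)2, t-BuOOH, Et3SiH, TsBr), in which the tertiary radical should take bromine from the axial face anti to chlorine. The route is rejoined at 14.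

**Further compounds**

F1 | step 4 | (5R)-5-[(2R)-2-hydroxy-6-methylhept-5-en-2-yl]-2-methyl-3-(trimethylsilyl)cyclohex-2-en-1-one (C5 epimer of 9) | CC(C)=CCC[C@@](C)(O)[C@H]1CC([Si](C)(C)C)=C(C)C(=O)C1
F2 | step 5 | organomercuric bromide analogue of 10 (HgBr in place of Br at oxane C5, same configuration) | CC1(C)O[C@@](C)([C@@H]2CC([Si](C)(C)C)=C(C)C(=O)C2)CC[C@@H]1[Hg]Br
F0 | step 8 | none | none
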